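**Plan**

1. Retrosynthetic cuts, in order: the benzyl and silyl groups; the C4(middle)–O bond of the C4–O–C4 bridge; O1–C8a together with C4–C4a of the middle unit (its ring C); the C4(upper)–C8(middle) bond. The lower unit is ent-epicatechin oxidised at C4.
2. Forward: (−)-epicatechin gives a 4-alkoxy donor, which alkylates 3,5-bis(benzyloxy)phenol ortho to the phenol oxygen. The phenol becomes a triflate, then an aryne, and an aldol-derived β-hydroxy Weinreb amide is annulated onto it, building ring C of the middle unit on the upper unit. The resulting C4 ketone is reduced and converted to a 4β-benzylthio donor, coupled with the lower-unit alcohol under AgBF4, desilylated and hydrogenolysed.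
3. Stereochemistry: upper unit C2/C3 from (−)-epicatechin, its C4 by attack anti to 3-OTBS. Middle unit C2/C3 from an Evans syn-glycolate aldol, carried through ring closure untouched; its C4 by attack on the flavan-4-yl cation anti to 3-OBn. Lower unit C2/C3 from (+)-epicatechin, its C4 by hydride addition anti to the axial 3-OTBS.
4. Enabling feature: in ring A of the middle unit, O1 (on C8a) and C4 (on C4a) sit on adjacent carbons; C8a is flanked by C8, which carries C4 of the upper unit, and C4a by the C5 oxygen. This edge is the retron of an aryne C4a≡C8a whose C5 alkoxy group steers an oxygen nucleophile to C8a, with the partner O1–C2–C3–C4(=O) being a β-hydroxy carbonyl compound. The phenol oxygen that first directs the upper unit to C8 then leaves as triflate.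

Key step: step 9

Assumption: (+)-epicatechin (2S,3S) is taken as purchasable. "4β" in the two (2R)-units means trans to the 3-oxygen; "all-cis" in the lower unit means 2-aryl, 3-O and 4-O on one face.

**Route**

Step 1
Reactants: 1 (−)-epicatechin
Product: 2 5,7,3',4'-tetra-O-benzyl-(−)-epicatechin
Conditions: BnBr, K2CO3, DMF, 0 °C to rt
Reagents that add atoms: benzyl bromide (BrCc1ccccc1)
Why: Williamson etherification in which the four phenols, far more acidic than the C3 alcohol, are alkylated selectively and no stereocentre is touched.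

Step 2
Reactants: 2 5,7,3',4'-tetra-O-benzyl-(−)-epicatechin
Product: 3 4β-(2-ethoxyethoxy)-5,7,3',4'-tetra-O-benzyl-(−)-epicatechin
Conditions: DDQ, 2-ethoxyethanol, CH2Cl2, rt
Reagents that add atoms: 2-ethoxyethanol (CCOCCO)
Why: DDQ-mediated benzylic C–H oxidation, in which hydride abstraction at C4 gives a cation stabilised by the ring A oxygens that the alcohol captures anti to the 3-hydroxyl, setting the 4β (3,4-trans) ether.

Step 3
Reactants: 3 4β-(2-ethoxyethoxy)-5,7,3',4'-tetra-O-benzyl-(−)-epicatechin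
Product: 4 3-O-TBS ether of 3
Conditions: TBSCl, imidazole, DMF, rt to 40 °C
Reagents that add atoms: tert-butyldimethylsilyl chloride (CC(C)(C)[Si](C)(C)Cl)
Why: Silylation of the secondary alcohol under basic conditions that do not ionise the 4-alkoxy group, so that this oxygen stays out of the later aryne and cation chemistry.

Step 4
Reactants: 4 3-O-TBS ether of 3; 5 3,5-bis(benzyloxy)phenol (excess)
Product: 6 4β-[2,4-bis(benzyloxy)-6-hydroxyphenyl]-5,7,3',4'-tetra-O-benzyl-3-O-TBS-(−)-epicatechin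
Conditions: TMSOTf, CH2Cl2, −78 to −20 °C
Reagents that add atoms: none
Why: Friedel–Crafts alkylation in which TMSOTf ionises the 4-alkoxy group and the excess phenol takes up the flavan-4-yl cation at the carbon ortho to its hydroxyl (O-alkylation and ion-pair return; the para carbon lies between two benzyloxy groups) from the face anti to 3-OTBS, setting the 4β centre and placing the upper unit on the future C8.

Step 5
Reactants: 6 4β-[2,4-bis(benzyloxy)-6-hydroxyphenyl]-5,7,3',4'-tetra-O-benzyl-3-O-TBS-(−)-epicatechin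
Product: 7 aryl triflate of 6
Conditions: Tf2O, pyridine, CH2Cl2, 0 °C
Reagents that add atoms: triflic anhydride (O=S(=O)(OS(=O)(=O)C(F)(F)F)C(F)(F)F)
Why: O-sulfonylation of the phenol, which turns the oxygen that steered the alkylation into the leaving group needed for aryne formation.

Step 6
Reactants: 8 (S)-4-benzyloxazolidin-2-one; 9 (benzyloxy)acetyl chloride
Product: 10 (S)-4-benzyl-3-[(benzyloxy)acetyl]oxazolidin-2-one
Conditions: n-BuLi, THF, −78 °C
Reagents that add atoms: none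
Why: N-acylation of the lithiated oxazolidinone by the acid chloride, the standard preparation of an Evans glycolate imide.

Step 7
Reactants: 10 (S)-4-benzyl-3-[(benzyloxy)acetyl]oxazolidin-2-one; 11 3,4-bis(benzyloxy)benzaldehyde
Product: 12 (S)-4-benzyl-3-[(2S,3R)-2-(benzyloxy)-3-[3,4-bis(benzyloxy)phenyl]-3-hydroxypropanoyl]oxazolidin-2-one
Conditions: Bu2BOTf, Et3N, CH2Cl2, −78 to 0 °C; then pH 7 buffer, MeOH, H2O2
Reagents that add atoms: none
Why: Evans syn-aldol reaction in which the Z-boron enolate reacts through a chair transition state on the face left open by the benzyl group of the auxiliary, setting C2 (S) and C3 (R) of the chain, the future C3 and C2 of the middle unit, in the syn relation that becomes 2,3-cis.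

Step 8
Reactants: 12 syn-aldol adduct
Product: 13 (2S,3R)-2-(benzyloxy)-3-[3,4-bis(benzyloxy)phenyl]-3-hydroxy-N-methoxy-N-methylpropanamide
Conditions: MeNHOMe·HCl, AlMe3, CH2Cl2, −20 to 0 °C
Reagents that add atoms: N,O-dimethylhydroxylamine hydrochloride (CNOC.Cl)
Why: Aluminium amide transamination at the exocyclic carbonyl (Weinreb amide formation), assisted by the free β-hydroxyl and leaving both stereocentres untouched.

Step 9
Reactants: 7 aryl triflate of 6; 13 β-hydroxy Weinreb amide (as its lithium alkoxide)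
Product: 17 protected dimeric flavanonol (ring C of the middle unit closed), via aryne 14 (not isolated), via aryllithium 15 (not isolated), via lithium hemiaminal 16 (not isolated)
Conditions: lithium 2,2,6,6-tetramethylpiperidide (2.6 equiv), THF, −78 to −30 °C; aq NH4Cl
Reagents that add atoms: none
Why: Proposed new method: lithium tetramethylpiperidide should remove the only ring proton ortho to the triflate of 7 (C4a–H, also acidified by the C5 benzyloxy group; the other ortho position carries the upper unit), and loss of lithium triflate gives aryne 14 (C4a≡C8a), to which the alkoxide of 13 adds through oxygen at C8a, forming the O1–C8a bond and aryllithium 15 at C4a, which is acylated by the tethered Weinreb amide to the chelated hemiaminal 16, releasing ketone 17 only on quench. The closest known reaction type is the annulation of arynes by ortho-hydroxyaryl esters (oxygen addition, then intramolecular acyl substitution by the aryl anion, giving xanthones), here transposed to an aliphatic β-hydroxy Weinreb amide and to an aryne generated from an aryl triflate with a lithium amide. Ring C of the middle unit is closed by a 6-exo-trig acyl substitution of C4a on C4 that follows the O1–C8a bond formation, a formal [4+2] annulation across the aryne. No stereocentre is created: C2 and C3 come from 13, no bond to either is broken, and C3 cannot enolise because the ketone stays masked as the hemiaminal until work-up. The step needs O-attack at C8a and not at C4a, which the C5 benzyloxy group should secure by polarising the aryne so that the nucleophile enters at the carbon remote from it and the carbanion develops next to oxygen; it also needs aryl deprotonation to outrun deprotonation alpha to the amide, which the neighbouring alkoxide of 13 disfavours, while the axial 3-OTBS oxygen of the upper unit lies anti to the aryl group and cannot reach C8a.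

Step 10
Reactants: 17 protected dimeric flavanonol
Product: 18 4-alcohol of 17 (3,4-cis expected)
Conditions: NaBH4, THF/MeOH, −20 to 0 °C
Reagents that add atoms: none
Why: Borohydride reduction of the aryl ketone with hydride entering anti to the axial 3-benzyloxy group; the configuration at C4 is of no consequence because C4 is ionised in step 11.

Step 11
Reactants: 18 4-alcohol of 17
Product: 19 4β-benzylthio derivative of the dimer
Conditions: phenylmethanethiol, BF3·OEt2, CH2Cl2, −78 to −40 °C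
Reagents that add atoms: phenylmethanethiol (SCc1ccccc1)
Why: Lewis-acid promoted SN1 thiolysis of the benzylic alcohol, the thiol adding to the flavan-4-yl cation anti to 3-OBn (4β), with the interflavan C–C bond and the silyl ether stable at low temperature.

Step 12
Reactants: 20 (+)-epicatechin
Product: 21 5,7,3',4'-tetra-O-benzyl-(+)-epicatechin
Conditions: BnBr, K2CO3, DMF, 0 °C to rt
Reagents that add atoms: benzyl bromide (BrCc1ccccc1)
Why: Williamson etherification of the four phenols as in step 1.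

Step 13
Reactants: 21 5,7,3',4'-tetra-O-benzyl-(+)-epicatechin
Product: 22 3-O-TBS ether of 21
Conditions: TBSCl, imidazole, DMF, rt
Reagents that add atoms: tert-butyldimethylsilyl chloride (CC(C)(C)[Si](C)(C)Cl)
Why: Silylation of the only free hydroxyl, giving the group that later directs the hydride.

Step 14
Reactants: 22 3-O-TBS ether of 21
Product: 23 (2S,3S,4R)-4-hydroxy derivative (3,4-trans)
Conditions: DDQ, CH2Cl2/H2O, rt
Reagents that add atoms: water (O)
Why: DDQ benzylic oxidation with water as nucleophile, which adds to the C4 cation anti to 3-OTBS; this configuration is corrected in steps 15 and 16.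

Step 15
Reactants: 23 4-hydroxy derivative (3,4-trans)
Product: 24 flavan-4-one of the lower unit
Conditions: Dess–Martin periodinane, NaHCO3, CH2Cl2, 0 °C to rt
Reagents that add atoms: none
Why: Dess–Martin oxidation of the benzylic alcohol under buffered conditions that spare the silyl ether and the C2/C3 centres.

Step 16
Reactants: 24 flavan-4-one of the lower unit
Product: 25 (2S,3S,4S)-4-alcohol (all-cis)
Conditions: NaBH4, THF/MeOH, −20 °C
Reagents that add atoms: none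
Why: Hydride adds to the carbonyl pseudo-axially and anti to the axial 3-OTBS group, giving the 3,4-cis alcohol so that 2-aryl, 3-O and 4-O are all on one face.

Step 17
Reactants: 19 4β-benzylthio donor (added slowly); 25 all-cis alcohol (excess)
Product: 26 fully protected trimer with the C4–O–C4 bridge
Conditions: AgBF4, 2,6-di-tert-butyl-4-methylpyridine, 4 Å molecular sieves, CH2Cl2, −40 to 0 °C
Reagents that add atoms: none
Why: Thiophile-promoted SN1 etherification (the flavan analogue of a thioglycoside glycosylation) in which AgBF4 removes the benzylthio group, alcohol 25 captures the cation anti to 3-OBn (4β), the hindered pyridine takes up HBF4 so that neither C4–O bond can ionise again, and C4 of the lower unit keeps its configuration because its C–O bond is never broken.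

Step 18
Reactants: 26 fully protected trimer
Product: 27 trideca-O-benzyl trimer with free 3-hydroxyls on the upper and lower units
Conditions: TBAF, AcOH, THF, rt to 40 °C
Reagents that add atoms: none
Why: Fluoride cleavage of the two secondary silyl ethers, buffered with acetic acid so that the bridge is not exposed to strong base.

Step 19
Reactants: 27 trideca-O-benzyl trimer
Product: 28 target CNP0310719.1
Conditions: H2 (1 atm), Pd(OH)2/C, THF/MeOH, rt, stopped at full debenzylation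
Reagents that add atoms: none
Why: Hydrogenolysis of the thirteen benzyl ethers, whose primary benzylic C–O bonds should cleave faster than the hindered secondary C4–O bonds of the bridge.

**Compound list**

1 | (−)-epicatechin, (2R,3R)-2-(3,4-dihydroxyphenyl)chromane-3,5,7-triol | Oc1cc(O)c2c(c1)O[C@H](c1ccc(O)c(O)c1)[C@H](O)C2 | starting material
2 | 5,7,3',4'-tetra-O-benzyl-(−)-epicatechin | c1ccccc1COc1cc(OCc3ccccc3)c2c(c1)O[C@H](c1ccc(OCc3ccccc3)c(OCc3ccccc3)c1)[C@H](O)C2 | intermediate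
3 | 4β-(2-ethoxyethoxy)-5,7,3',4'-tetra-O-benzyl-(−)-epicatechin (3,4-trans) | c1ccccc1COc1cc(OCc3ccccc3)c2c(c1)O[C@H](c1ccc(OCc3ccccc3)c(OCc3ccccc3)c1)[C@H](O)[C@H]2OCCOCC | intermediate
4 | 3-O-TBS ether of 3 (donor of the upper unit) | c1ccccc1COc1cc(OCc3ccccc3)c2c(c1)O[C@H](c1ccc(OCc3ccccc3)c(OCc3ccccc3)c1)[C@H](O[Si](C)(C)C(C)(C)C)[C@H]2OCCOCC | intermediate
5 | 3,5-bis(benzyloxy)phenol | Oc1cc(OCc2ccccc2)cc(OCc2ccccc2)c1 | starting material
6 | 4β-[2,4-bis(benzyloxy)-6-hydroxyphenyl]-5,7,3',4'-tetra-O-benzyl-3-O-TBS-(−)-epicatechin | c1ccccc1COc1cc(OCc3ccccc3)c2c(c1)O[C@H](c1ccc(OCc3ccccc3)c(OCc3ccccc3)c1)[C@H](O[Si](C)(C)C(C)(C)C)[C@H]2c1c(OCc3ccccc3)cc(OCc3ccccc3)cc1O | intermediate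
7 | aryl triflate of 6 (triflate on the former phenol oxygen) | c1ccccc1COc1cc(OCc3ccccc3)c2c(c1)O[C@H](c1ccc(OCc3ccccc3)c(OCc3ccccc3)c1)[C@H](O[Si](C)(C)C(C)(C)C)[C@H]2c1c(OCc3ccccc3)cc(OCc3ccccc3)cc1OS(=O)(=O)C(F)(F)F | intermediate
8 | (S)-4-benzyloxazolidin-2-one | O=C1N[C@@H](Cc2ccccc2)CO1 | starting material
9 | (benzyloxy)acetyl chloride | O=C(Cl)COCc1ccccc1 | starting material
10 | (S)-4-benzyl-3-[(benzyloxy)acetyl]oxazolidin-2-one | O=C(COCc1ccccc1)N1[C@@H](Cc2ccccc2)COC1=O | intermediate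
11 | 3,4-bis(benzyloxy)benzaldehyde | O=Cc1ccc(OCc2ccccc2)c(OCc2ccccc2)c1 | starting material
12 | (S)-4-benzyl-3-[(2S,3R)-2-(benzyloxy)-3-[3,4-bis(benzyloxy)phenyl]-3-hydroxypropanoyl]oxazolidin-2-one | O[C@H](c1ccc(OCc2ccccc2)c(OCc2ccccc2)c1)[C@H](OCc1ccccc1)C(=O)N1[C@@H](Cc2ccccc2)COC1=O | intermediate
13 | (2S,3R)-2-(benzyloxy)-3-[3,4-bis(benzyloxy)phenyl]-3-hydroxy-N-methoxy-N-methylpropanamide | O[C@H](c1ccc(OCc2ccccc2)c(OCc2ccccc2)c1)[C@H](OCc1ccccc1)C(=O)N(C)OC | intermediate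
14 | aryne from 7 (triflate and neighbouring ring hydrogen removed; triple bond C4a≡C8a of the future middle unit, upper unit on the adjacent carbon) | c1ccccc1COc1cc(OCc3ccccc3)c2c(c1)O[C@H](c1ccc(OCc3ccccc3)c(OCc3ccccc3)c1)[C@H](O[Si](C)(C)C(C)(C)C)[C@H]2C1=C(OCc3ccccc3)C=C(OCc3ccccc3)C#C1 | intermediate
15 | aryllithium (alkoxide oxygen of 13 bound to C8a, lithium on C4a, Weinreb amide intact) | c1ccccc1COc1cc(OCc3ccccc3)c2c(c1)O[C@H](c1ccc(OCc3ccccc3)c(OCc3ccccc3)c1)[C@H](O[Si](C)(C)C(C)(C)C)[C@H]2c1c(OCc3ccccc3)cc(OCc3ccccc3)c([Li])c1O[C@H](c1ccc(OCc3ccccc3)c(OCc3ccccc3)c1)[C@H](OCc1ccccc1)C(=O)N(C)OC | intermediate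
16 | cyclised lithium hemiaminal (C4 of the middle unit bears OLi and N(OMe)Me) | c1ccccc1COc1cc(OCc3ccccc3)c2c(c1)O[C@H](c1ccc(OCc3ccccc3)c(OCc3ccccc3)c1)[C@H](O[Si](C)(C)C(C)(C)C)[C@H]2c1c(OCc3ccccc3)cc(OCc3ccccc3)c2c1O[C@H](c1ccc(OCc3ccccc3)c(OCc3ccccc3)c1)[C@H](OCc1ccccc1)C2(O[Li])N(C)OC | intermediate
17 | protected dimeric flavanonol: upper unit of 6 joined 4β→8 to (2R,3S)-3,5,7-tris(benzyloxy)-2-[3,4-bis(benzyloxy)phenyl]chroman-4-one | c1ccccc1COc1cc(OCc3ccccc3)c2c(c1)O[C@H](c1ccc(OCc3ccccc3)c(OCc3ccccc3)c1)[C@H](O[Si](C)(C)C(C)(C)C)[C@H]2c1c(OCc3ccccc3)cc(OCc3ccccc3)c2c1O[C@H](c1ccc(OCc3ccccc3)c(OCc3ccccc3)c1)[C@H](OCc1ccccc1)C2=O | intermediate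
18 | 4-alcohol of 17 (4-OH cis to 3-OBn in the middle unit) | c1ccccc1COc1cc(OCc3ccccc3)c2c(c1)O[C@H](c1ccc(OCc3ccccc3)c(OCc3ccccc3)c1)[C@H](O[Si](C)(C)C(C)(C)C)[C@H]2c1c(OCc3ccccc3)cc(OCc3ccccc3)c2c1O[C@H](c1ccc(OCc3ccccc3)c(OCc3ccccc3)c1)[C@H](OCc1ccccc1)[C@@H]2O | intermediate
19 | 4β-benzylthio dimer (thio group trans to 3-OBn in the middle unit) | c1ccccc1COc1cc(OCc3ccccc3)c2c(c1)O[C@H](c1ccc(OCc3ccccc3)c(OCc3ccccc3)c1)[C@H](O[Si](C)(C)C(C)(C)C)[C@H]2c1c(OCc3ccccc3)cc(OCc3ccccc3)c2c1O[C@H](c1ccc(OCc3ccccc3)c(OCc3ccccc3)c1)[C@H](OCc1ccccc1)[C@H]2SCc1ccccc1 | intermediate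
20 | (+)-epicatechin, (2S,3S)-2-(3,4-dihydroxyphenyl)chromane-3,5,7-triol | C1c2c(O)cc(O)cc2O[C@@H](c2ccc(O)c(O)c2)[C@H]1O | starting material
21 | 5,7,3',4'-tetra-O-benzyl-(+)-epicatechin | C1c2c(OCc3ccccc3)cc(OCc3ccccc3)cc2O[C@@H](c2ccc(OCc3ccccc3)c(OCc3ccccc3)c2)[C@H]1O | intermediate
22 | 3-O-TBS ether of 21 | C1c2c(OCc3ccccc3)cc(OCc3ccccc3)cc2O[C@@H](c2ccc(OCc3ccccc3)c(OCc3ccccc3)c2)[C@H]1O[Si](C)(C)C(C)(C)C | intermediate
23 | (2S,3S,4R)-4-hydroxy derivative of 22 (3,4-trans) | O[C@@H]1c2c(OCc3ccccc3)cc(OCc3ccccc3)cc2O[C@@H](c2ccc(OCc3ccccc3)c(OCc3ccccc3)c2)[C@H]1O[Si](C)(C)C(C)(C)C | intermediate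
24 | (2S,3R)-5,7-bis(benzyloxy)-2-[3,4-bis(benzyloxy)phenyl]-3-(TBS-oxy)chroman-4-one | O=C1c2c(OCc3ccccc3)cc(OCc3ccccc3)cc2O[C@@H](c2ccc(OCc3ccccc3)c(OCc3ccccc3)c2)[C@H]1O[Si](C)(C)C(C)(C)C | intermediate
25 | (2S,3S,4S)-4-alcohol of the lower unit (all-cis) | O[C@H]1c2c(OCc3ccccc3)cc(OCc3ccccc3)cc2O[C@@H](c2ccc(OCc3ccccc3)c(OCc3ccccc3)c2)[C@H]1O[Si](C)(C)C(C)(C)C | intermediate
26 | fully protected trimer (thirteen benzyl ethers, two TBS ethers, C4–O–C4 bridge) | c1ccccc1COc1cc(OCc3ccccc3)c2c(c1)O[C@H](c1ccc(OCc3ccccc3)c(OCc3ccccc3)c1)[C@H](O[Si](C)(C)C(C)(C)C)[C@H]2c1c(OCc3ccccc3)cc(OCc3ccccc3)c2c1O[C@H](c1ccc(OCc3ccccc3)c(OCc3ccccc3)c1)[C@H](OCc1ccccc1)[C@H]2O[C@H]1c2c(OCc3ccccc3)cc(OCc3ccccc3)cc2O[C@@H](c2ccc(OCc3ccccc3)c(OCc3ccccc3)c2)[C@H]1O[Si](C)(C)C(C)(C)C | intermediate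
27 | trideca-O-benzyl trimer (3-OH free on upper and lower units) | c1ccccc1COc1cc(OCc3ccccc3)c2c(c1)O[C@H](c1ccc(OCc3ccccc3)c(OCc3ccccc3)c1)[C@H](O)[C@H]2c1c(OCc3ccccc3)cc(OCc3ccccc3)c2c1O[C@H](c1ccc(OCc3ccccc3)c(OCc3ccccc3)c1)[C@H](OCc1ccccc1)[C@H]2O[C@H]1c2c(OCc3ccccc3)cc(OCc3ccccc3)cc2O[C@@H](c2ccc(OCc3ccccc3)c(OCc3ccccc3)c2)[C@H]1O | intermediate
28 | CNP0310719.1 | Oc1cc(O)c2c(c1)O[C@H](c1ccc(O)c(O)c1)[C@H](O)[C@H]2c1c(O)cc(O)c2c1O[C@H](c1ccc(O)c(O)c1)[C@H](O)[C@H]2O[C@H]1c2c(O)cc(O)cc2O[C@@H](c2ccc(O)c(O)c2)[C@H]1O | target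

**Count and risks**

Total step count: 19. Longest linear sequence: 11 steps (1–5, 9–11, 17–19).

Steps most likely to fail:

Step 9 (labelled step). What may go wrong: the ortho-lithiated triflate may undergo anionic thia-Fries rearrangement instead of losing triflate; the alkoxide may add to the wrong aryne carbon (C4a) under steric pressure from the neighbouring upper unit; or deprotonation alpha to the amide may erode the C3 configuration. Fallback by known chemistry, setting out from 2 and 4: 2 is benzylated at O3 (NaH, BnBr, DMF) to 3,5,7,3',4'-penta-O-benzyl-(−)-epicatechin F1. Donor 4 is condensed with an excess of F1 (TMSOTf, CH2Cl2, −78 °C; Friedel–Crafts attack by C8 of F1 anti to 3-OTBS) to the 4β→8 linked dimer F2. DDQ in wet CH2Cl2 should hydroxylate the only benzylic methylene, C4 of the lower flavan, to the 4-hydroxy dimer F3. Thiolysis (phenylmethanethiol, BF3·OEt2) comes back to the route at 19. This fallback takes the heterocycle of the middle unit from natural epicatechin instead of building it.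

Step 17. What may go wrong: the hindered hydroxyl of 25 may be too slow, so that the cation is captured by arene carbons (C6/C8 of the excess alcohol) to give C–C linked products, or re-ionisation may scramble the bridge. Fallback, setting out from 25 and 19: the nucleophilic ring carbons of the alcohol are capped with bromine (NBS, 2 equiv, CH2Cl2, −20 °C) to give the 6,8-dibromo all-cis alcohol F4. Coupling with 19 under the conditions of step 17 gives the dibromo protected trimer F5. TBAF/AcOH gives the desilylated dibromo trimer F6. Hydrogenolysis over Pd(OH)2/C with Et3N removes bromine and benzyl together and comes back to the route at 28.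

Step 19. What may go wrong: once the phenols are freed, Pd may hydrogenolyse the bis-benzylic C4–O bonds of the bridge along with the benzyl ethers. Fallback, setting out from 17 and 24 (both are ketones and carry no sp3 C4–O bond): benzyl is exchanged for silyl before the bridge exists. Hydrogenolysis (H2, Pd(OH)2/C) of 17 gives the phenol-free dimeric flavanonol F7, and of 24 the lower-unit tetraphenol ketone F11. Silylation (TBSOTf, 2,6-lutidine) gives the per-TBS dimer ketone F8 and the per-TBS lower ketone F12. NaBH4 gives the per-TBS dimer 4-alcohol F9 and the per-TBS all-cis alcohol F13. Thiolysis of F9 (phenylmethanethiol, BF3·OEt2) gives the per-TBS 4β-benzylthio dimer F10. Coupling of F10 with F13 (AgBF4, hindered pyridine) gives the per-TBS trimer F14. Buffered fluoride (HF·pyridine in pyridine/THF) removes all silyl groups and comes back to the route at 28.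

**Further compounds**

F1 | step 9 | 3,5,7,3',4'-penta-O-benzyl-(−)-epicatechin | c1ccccc1COc1cc(OCc3ccccc3)c2c(c1)O[C@H](c1ccc(OCc3ccccc3)c(OCc3ccccc3)c1)[C@H](OCc1ccccc1)C2
F2 | step 9 | 4β→8 dimer of the upper unit of 4 and F1 (middle unit C4 is CH2) | c1ccccc1COc1cc(OCc3ccccc3)c2c(c1)O[C@H](c1ccc(OCc3ccccc3)c(OCc3ccccc3)c1)[C@H](O[Si](C)(C)C(C)(C)C)[C@H]2c1c(OCc3ccccc3)cc(OCc3ccccc3)c2c1O[C@H](c1ccc(OCc3ccccc3)c(OCc3ccccc3)c1)[C@H](OCc1ccccc1)C2
F3 | step 9 | 4β-hydroxy derivative of F2 (C4 epimer of 18) | c1ccccc1COc1cc(OCc3ccccc3)c2c(c1)O[C@H](c1ccc(OCc3ccccc3)c(OCc3ccccc3)c1)[C@H](O[Si](C)(C)C(C)(C)C)[C@H]2c1c(OCc3ccccc3)cc(OCc3ccccc3)c2c1O[C@H](c1ccc(OCc3ccccc3)c(OCc3ccccc3)c1)[C@H](OCc1ccccc1)[C@H]2O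
F4 | step 17 | 6,8-dibromo derivative of 25 | O[C@H]1c2c(OCc3ccccc3)c(Br)c(OCc3ccccc3)c(Br)c2O[C@@H](c2ccc(OCc3ccccc3)c(OCc3ccccc3)c2)[C@H]1O[Si](C)(C)C(C)(C)C
F5 | step 17 | protected trimer with 6,8-dibromo lower unit | c1ccccc1COc1cc(OCc3ccccc3)c2c(c1)O[C@H](c1ccc(OCc3ccccc3)c(OCc3ccccc3)c1)[C@H](O[Si](C)(C)C(C)(C)C)[C@H]2c1c(OCc3ccccc3)cc(OCc3ccccc3)c2c1O[C@H](c1ccc(OCc3ccccc3)c(OCc3ccccc3)c1)[C@H](OCc1ccccc1)[C@H]2O[C@H]1c2c(OCc3ccccc3)c(Br)c(OCc3ccccc3)c(Br)c2O[C@@H](c2ccc(OCc3ccccc3)c(OCc3ccccc3)c2)[C@H]1O[Si](C)(C)C(C)(C)C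
F6 | step 17 | desilylated dibromo trimer | c1ccccc1COc1cc(OCc3ccccc3)c2c(c1)O[C@H](c1ccc(OCc3ccccc3)c(OCc3ccccc3)c1)[C@H](O)[C@H]2c1c(OCc3ccccc3)cc(OCc3ccccc3)c2c1O[C@H](c1ccc(OCc3ccccc3)c(OCc3ccccc3)c1)[C@H](OCc1ccccc1)[C@H]2O[C@H]1c2c(OCc3ccccc3)c(Br)c(OCc3ccccc3)c(Br)c2O[C@@H](c2ccc(OCc3ccccc3)c(OCc3ccccc3)c2)[C@H]1O
F7 | step 19 | debenzylated dimeric flavanonol (upper 3-OTBS kept) | Oc1cc(O)c2c(c1)O[C@H](c1ccc(O)c(O)c1)[C@H](O[Si](C)(C)C(C)(C)C)[C@H]2c1c(O)cc(O)c2c1O[C@H](c1ccc(O)c(O)c1)[C@H](O)C2=O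
F8 | step 19 | per-TBS dimeric flavanonol | CC(C)(C)[Si](C)(C)Oc1cc(O[Si](C)(C)C(C)(C)C)c2c(c1)O[C@H](c1ccc(O[Si](C)(C)C(C)(C)C)c(O[Si](C)(C)C(C)(C)C)c1)[C@H](O[Si](C)(C)C(C)(C)C)[C@H]2c1c(O[Si](C)(C)C(C)(C)C)cc(O[Si](C)(C)C(C)(C)C)c2c1O[C@H](c1ccc(O[Si](C)(C)C(C)(C)C)c(O[Si](C)(C)C(C)(C)C)c1)[C@H](O[Si](C)(C)C(C)(C)C)C2=O
F9 | step 19 | per-TBS dimer 4-alcohol | CC(C)(C)[Si](C)(C)Oc1cc(O[Si](C)(C)C(C)(C)C)c2c(c1)O[C@H](c1ccc(O[Si](C)(C)C(C)(C)C)c(O[Si](C)(C)C(C)(C)C)c1)[C@H](O[Si](C)(C)C(C)(C)C)[C@H]2c1c(O[Si](C)(C)C(C)(C)C)cc(O[Si](C)(C)C(C)(C)C)c2c1O[C@H](c1ccc(O[Si](C)(C)C(C)(C)C)c(O[Si](C)(C)C(C)(C)C)c1)[C@H](O[Si](C)(C)C(C)(C)C)[C@@H]2O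
F10 | step 19 | per-TBS 4β-benzylthio dimer | CC(C)(C)[Si](C)(C)Oc1cc(O[Si](C)(C)C(C)(C)C)c2c(c1)O[C@H](c1ccc(O[Si](C)(C)C(C)(C)C)c(O[Si](C)(C)C(C)(C)C)c1)[C@H](O[Si](C)(C)C(C)(C)C)[C@H]2c1c(O[Si](C)(C)C(C)(C)C)cc(O[Si](C)(C)C(C)(C)C)c2c1O[C@H](c1ccc(O[Si](C)(C)C(C)(C)C)c(O[Si](C)(C)C(C)(C)C)c1)[C@H](O[Si](C)(C)C(C)(C)C)[C@H]2SCc1ccccc1
F11 | step 19 | debenzylated lower-unit ketone (3-OTBS kept) | O=C1c2c(O)cc(O)cc2O[C@@H](c2ccc(O)c(O)c2)[C@H]1O[Si](C)(C)C(C)(C)C
F12 | step 19 | per-TBS lower-unit ketone | O=C1c2c(O[Si](C)(C)C(C)(C)C)cc(O[Si](C)(C)C(C)(C)C)cc2O[C@@H](c2ccc(O[Si](C)(C)C(C)(C)C)c(O[Si](C)(C)C(C)(C)C)c2)[C@H]1O[Si](C)(C)C(C)(C)C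
F13 | step 19 | per-TBS all-cis lower-unit 4-alcohol | O[C@H]1c2c(O[Si](C)(C)C(C)(C)C)cc(O[Si](C)(C)C(C)(C)C)cc2O[C@@H](c2ccc(O[Si](C)(C)C(C)(C)C)c(O[Si](C)(C)C(C)(C)C)c2)[C@H]1O[Si](C)(C)C(C)(C)C
F14 | step 19 | per-TBS trimer with the C4–O–C4 bridge | CC(C)(C)[Si](C)(C)Oc1cc(O[Si](C)(C)C(C)(C)C)c2c(c1)O[C@H](c1ccc(O[Si](C)(C)C(C)(C)C)c(O[Si](C)(C)C(C)(C)C)c1)[C@H](O[Si](C)(C)C(C)(C)C)[C@H]2c1c(O[Si](C)(C)C(C)(C)C)cc(O[Si](C)(C)C(C)(C)C)c2c1O[C@H](c1ccc(O[Si](C)(C)C(C)(C)C)c(O[Si](C)(C)C(C)(C)C)c1)[C@H](O[Si](C)(C)C(C)(C)C)[C@H]2O[C@H]1c2c(O[Si](C)(C)C(C)(C)C)cc(O[Si](C)(C)C(C)(C)C)cc2O[C@@H](c2ccc(O[Si](C)(C)C(C)(C)C)c(O[Si](C)(C)C(C)(C)C)c2)[C@H]1O[Si](C)(C)C(C)(C)C
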